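The benzene ring is built, not bought. Methyl propiolate is brominated to methyl 3-bromopropiolate, whose alkyne carbons become ring atoms C1 (bearing the carbinol carbon) and C2 (bearing the methoxy oxygen); isoprene supplies C3–C6 with the methyl on C4. One thermal [4+2] cycloaddition of these two partners forms C2–C3 and C6–C1 and gives a 1,4-cyclohexadiene in which the C2 bromide is a vinylogous acyl bromide, so methoxide enters at C2 alone before dehydrogenation to the arene. The ester carbon then becomes the tertiary carbinol through double vinyl addition, ozonolysis–reduction and acylation of the two primary hydroxyls.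

Key step: step 2

Remark on the chemistry: the target has no stereocentre, because the carbinol carbon carries two identical isobutyryloxymethyl arms. Ring atoms are numbered C1 (carbinol-bearing), C2 (OMe), C4 (Me) throughout.

Step 1
Reactants: 1 methyl propiolate
Product: 2 methyl 3-bromopropiolate
Conditions: NBS (1.1 equiv), AgNO3 (10 mol %), acetone, rt, dark
Reagents that add atoms: N-bromosuccinimide, O=C1CCC(=O)N1Br
Why: Silver-catalysed electrophilic bromination of a terminal alkyne with NBS (through the silver acetylide) is the standard entry to 3-bromopropiolates and leaves the ester untouched.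

Step 2
Reactants: 2 methyl 3-bromopropiolate; 3 isoprene
Product: 4 methyl 2-bromo-4-methylcyclohexa-1,4-diene-1-carboxylate
Conditions: isoprene (5 equiv), BHT (1 mol %), toluene, 90 °C, sealed tube
Reagents that add atoms: none
Why: Thermal, concerted but asynchronous [4+2] cycloaddition (Diels–Alder reaction) between the isoprene HOMO and the LUMO of the electron-poor bromoalkynoate, with the bond to the bromine-bearing β-carbon the more advanced one in the transition state. The closest known reaction type is the Diels–Alder reaction of 3-halopropiolate esters with 1,3-dienes, which gives 2-halocyclohexa-1,4-diene-1-carboxylates. The six-membered carbocycle is closed by intermolecular cycloaddition, both ring bonds (C2–C3 and C6–C1) being made in the same step, suprafacially on each partner. No stereocentre is created, since every new ring position is a CH2 group or a trigonal carbon. The step needs "para" regioselectivity, which rests on the larger HOMO coefficient at the isoprene CH2 attached to the methyl-bearing carbon pairing with the larger LUMO coefficient at the β-carbon of the ynoate; the preference is expected to be modest, so the minor 5-methyl isomer is removed by chromatography here or, failing that, after aromatization. Excess diene and a radical inhibitor should hold back oligomerization of isoprene and decomposition of the bromoalkyne.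

Step 3
Reactants: 4 methyl 2-bromo-4-methylcyclohexa-1,4-diene-1-carboxylate
Product: 5 methyl 2-methoxy-4-methylcyclohexa-1,4-diene-1-carboxylate
Conditions: NaOMe (1.1 equiv), MeOH, −20 → 0 °C, argon
Reagents that add atoms: sodium methoxide, [Na+].[O-]C
Why: Addition–elimination (nucleophilic vinylic substitution) at the β-carbon of the β-bromo enoate, a vinylogous acyl bromide, should place the methoxy group on C2 only, the matched methyl ester/methoxide pair making ester exchange invisible and the low temperature limiting base-induced double-bond migration.

Step 4
Reactants: 5 methyl 2-methoxy-4-methylcyclohexa-1,4-diene-1-carboxylate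
Product: 6 methyl 2-methoxy-4-methylbenzoate
Conditions: DDQ (1.1 equiv), toluene, rt
Reagents that add atoms: none
Why: DDQ dehydrogenation of a 1,4-cyclohexadiene (hydride abstraction from the doubly allylic, enol-ether-activated C3 methylene, then proton loss) should give the arene under neutral, anhydrous conditions that spare the ester and the aryl methyl group.

Step 5
Reactants: 6 methyl 2-methoxy-4-methylbenzoate
Product: 8 3-(2-methoxy-4-methylphenyl)penta-1,4-dien-3-ol, via aryl vinyl ketone 7 (not isolated)
Conditions: vinylmagnesium bromide (3.5 equiv), LaCl3·2LiCl (0.3 equiv), THF, −20 → 0 °C; aq NH4Cl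
Reagents that add atoms: vinylmagnesium bromide, C=C[Mg]Br
Why: Double Grignard addition to an ester through the aryl vinyl ketone, the oxophilic lanthanum salt steering both additions to the carbonyl carbon and away from conjugate addition; the new carbinol carbon bears two identical vinyl groups and is not a stereocentre.

Step 6
Reactants: 8 3-(2-methoxy-4-methylphenyl)penta-1,4-dien-3-ol
Product: 10 2-(2-methoxy-4-methylphenyl)propane-1,2,3-triol, via hydroxy dialdehyde 9 (not isolated)
Conditions: O3, CH2Cl2/MeOH (4:1), −78 °C, Sudan red 7B end-point; then NaBH4 (6 equiv), −78 °C → rt
Reagents that add atoms: ozone, [O-][O+]=O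
Why: Ozonolysis of the two monosubstituted alkenes, which react with ozone far faster than the anisole ring, followed by borohydride reduction of the peroxidic intermediates and aldehydes in the same flask should give the 2-aryl glycerol without isolation of the sensitive dialdehyde; the two arms stay identical, so no stereocentre arises.

Step 7
Reactants: 10 2-(2-methoxy-4-methylphenyl)propane-1,2,3-triol
Product: 11 2-hydroxy-2-(2-methoxy-4-methylphenyl)propane-1,3-diyl bis(2-methylpropanoate)
Conditions: isobutyryl chloride (2.2 equiv), pyridine, CH2Cl2, −10 → 0 °C
Reagents that add atoms: isobutyryl chloride, CC(C)C(=O)Cl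
Why: Chemoselective O-acylation with an acid chloride and pyridine (Einhorn-type esterification) should esterify the two primary hydroxyls, the hindered tertiary benzylic hydroxyl being inert at this temperature without a nucleophilic catalyst.

Compound list
1 | methyl propiolate | C#CC(=O)OC | starting material
2 | methyl 3-bromopropiolate | COC(=O)C#CBr | intermediate
3 | isoprene (2-methylbuta-1,3-diene) | C=CC(C)=C | starting material
4 | methyl 2-bromo-4-methylcyclohexa-1,4-diene-1-carboxylate | COC(=O)C1=C(Br)CC(C)=CC1 | intermediate
5 | methyl 2-methoxy-4-methylcyclohexa-1,4-diene-1-carboxylate | COC(=O)C1=C(OC)CC(C)=CC1 | intermediate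
6 | methyl 2-methoxy-4-methylbenzoate | COC(=O)c1ccc(C)cc1OC | intermediate
7 | 1-(2-methoxy-4-methylphenyl)prop-2-en-1-one (aryl vinyl ketone) | C=CC(=O)c1ccc(C)cc1OC | intermediate (not isolated)
8 | 3-(2-methoxy-4-methylphenyl)penta-1,4-dien-3-ol | C=CC(O)(C=C)c1ccc(C)cc1OC | intermediate
9 | 2-hydroxy-2-(2-methoxy-4-methylphenyl)propanedial (present largely as peroxidic methanol adducts) | COc1cc(C)ccc1C(O)(C=O)C=O | intermediate (not isolated)
10 | 2-(2-methoxy-4-methylphenyl)propane-1,2,3-triol | COc1cc(C)ccc1C(O)(CO)CO | intermediate
11 | 2-hydroxy-2-(2-methoxy-4-methylphenyl)propane-1,3-diyl bis(2-methylpropanoate) | COc1cc(C)ccc1C(O)(COC(=O)C(C)C)COC(=O)C(C)C | target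

Total step count: 7
Longest linear sequence: 7 steps (1 → 2 → 4 → 5 → 6 → 8 → 10 → 11; isoprene 3 enters at step 2)

Steps most likely to fail

Step 2. Regiocontrol may be too weak to leave a separable excess of the 4-methyl adduct, and oligomerization of isoprene or thermal loss of the bromoalkyne may erode conversion. The fallback sets out from isoprene 3 and methyl propiolate 1. An AlCl3-catalysed Diels–Alder reaction (AlCl3 0.2 equiv, CH2Cl2, 0 °C → rt), a variant known for a much stronger para preference than the thermal reaction, should give methyl 4-methylcyclohexa-1,4-diene-1-carboxylate F1. DDQ in toluene would aromatize it to methyl 4-methylbenzoate F2. Ester-directed ortho C–H oxygenation with catalytic [RuCl2(p-cymene)]2 and K2S2O8 in CF3CO2H/(CF3CO)2O at 80 °C should give methyl 4-methyl-2-(trifluoroacetoxy)benzoate F3; the two ortho positions are equivalent, so no regiochemical question arises. F3 is cleaved on aqueous work-up to methyl 2-hydroxy-4-methylbenzoate F4. O-Methylation (MeI, K2CO3, acetone) comes back to the route at 6. The C2 oxygen is then introduced by C–H functionalization instead of through the bromide, and steps 1, 3 and 4 are not needed.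

Step 3. Base-promoted migration of the ring double bonds with loss of HBr, or adventitious oxidation to the unreactive bromoarene, may outrun the substitution. The fallback sets out from 4 and reverses the order of events. DDQ (toluene, rt) should give methyl 2-bromo-4-methylbenzoate F5. An Ullmann-type copper-catalysed methoxylation (CuI 10 mol %, 1,10-phenanthroline, NaOMe, MeOH/DMF, 100 °C) then replaces the aryl bromide by methoxide and comes back at 6.

Step 5. The second vinyl nucleophile may add in conjugate fashion to the transient aryl vinyl ketone 7, that enone may oligomerize, or the doubly allylic benzylic alcohol may undergo acid-triggered allylic transposition on isolation. The fallback sets out from 6. (Benzyloxymethyl)lithium, generated from tributyl[(benzyloxy)methyl]stannane and n-BuLi in THF at −78 °C, is added twice to the ester to give 1,3-bis(benzyloxy)-2-(2-methoxy-4-methylphenyl)propan-2-ol F6. Hydrogenolysis (H2, Pd/C, EtOAc, rt) removes both benzyl groups and comes back at triol 10, so the ozonolysis of step 6 is bypassed as well.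

Further compounds
F1 | step 2 | methyl 4-methylcyclohexa-1,4-diene-1-carboxylate | COC(=O)C1=CCC(C)=CC1
F2 | step 2 | methyl 4-methylbenzoate | COC(=O)c1ccc(C)cc1
F3 | step 2 | methyl 4-methyl-2-(trifluoroacetoxy)benzoate | COC(=O)c1ccc(C)cc1OC(=O)C(F)(F)F
F4 | step 2 | methyl 2-hydroxy-4-methylbenzoate | COC(=O)c1ccc(C)cc1O
F5 | step 3 | methyl 2-bromo-4-methylbenzoate | COC(=O)c1ccc(C)cc1Br
F6 | step 5 | 1,3-bis(benzyloxy)-2-(2-methoxy-4-methylphenyl)propan-2-ol | COc1cc(C)ccc1C(O)(COCc1ccccc1)COCc1ccccc1
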